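(The data stem from a simulated flask on assumed constants.)

I started from the autumn run, the only earlier run, and asked what it could tell me about Q in the flask below.

common to all: D 5 mol%

| flask | X | Q | remark | time |
|---|---|---|---|---|
| autumn | 1.6 M | 1.1 equiv | run made earlier |  |
| flask | 0.80 M | 1.10 equiv |  | 2.5 h |

- autumn (time / min: E / %, J / %): 4.00: 2.5, 5.7; 6.00: 1.6, 10.8; 8.00: 3.6, 11.9; 12.0: 8.0, 19.1; 20.0: 17.7, 22.6; 30.0: 27.4, 26.8; 50.0: 35.8, 29.8

(each reading ± 1 percentage point)

- percent here means X units held: one G counts as two
- steps under discussion: 2 X -> G; D + L <-> Z; Q + Z -> D + J; X + D -> D + L; Q + J -> E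
- no earlier run changes the charge of D; that part of a forecast is a guess

- share of E in E plus J at 5.0 min
- share of E in E plus J at 25 min
- share of E in E plus J at 2.5 h

1. Each J took one Q and each E took one more, so Q used, in percent of the X charged, was J plus twice E. I named the Q budget, the Q charged per X charged, which must equal J plus twice E plus the Q still left: 110% in the flask.

2. I called E plus J the yield. Where Q left is small, E is the budget minus the yield, so the share of E in E plus J (the over-reaction selectivity) is the budget over the yield, minus one.

3. The last autumn reading, at 50.0 min, gave a yield of 65.6% and Q used of 101%, which left 8.60%. With the yield frozen, the share came to 67.7%.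

4. All steps but Z falling back to D and L are bimolecular. I therefore took the flask, at the same equivalents and loading, as the autumn run on a clock stretched twice, so that 2.5 h in the flask matched 75.0 min in autumn, beyond the last reading.

5. The weak link was the frozen yield. Between the last two autumn readings, the yield gained 57.6% of each Q used. Spending what was left at that rate gave a yield of 70.6%, and I committed to a final share of 55.9%. The budget bears on the last time, so I gave no number for the two earlier ones.

The forecast gave 8%, 30% and 53%, the last of these on the ground that “Q is essentially spent, since J + 2E approaches 110”. My number stood higher than its last one.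

The flask gave 7.86%, 34.8% and 57.9%, with 1.9% of its Q left at 2.50 h.

    2 X → G (k = 2.42 × 10⁻⁴ L mol⁻¹ s⁻¹)
    D + L ⇌ Z (K = 27.0 L mol⁻¹, k = 0.0363 L mol⁻¹ s⁻¹)
    Q + Z → D + J (k = 0.0102 L mol⁻¹ s⁻¹)
    X + D → D + L (k = 0.0397 L mol⁻¹ s⁻¹)
    Q + J → E (k = 9.88 × 10⁻⁴ L mol⁻¹ s⁻¹)

The flask's yield at that time was 68.3%, lower than my 70.6%, and the budget less the Q left, taken over that yield, gives 58.0%. The shrinking supply of Q held the share down: the run with Q kept at its charge ended at 99.0%, against 57.9% as it stands.

In the neighbour flask with 8.5 mol% of D, subtracting its remaining X, L, G and Z from the X charged leaves a yield of 75.4%, and the budget gives a share of 45.9%. That neighbour's computed share was 45.7%, with 0.160% of its Q left.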